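**Assumptions:** The target is the erythro (7S,8R) 8-O-4′ ether joined to an all-trans (1S,2S,3R) 1-aryl-2,3-dimethyltetralin. I assume the catalyst enantiomers named below give these configurations; this is set by catalyst choice and has not been checked experimentally.

## Retrosynthetic overview
1. Disconnect the C7 carbinol (catalyst-controlled ketone reduction) and the C8–OAr ether (Mitsunobu inversion between the tetralin phenol and an (S)-α-hydroxy ketone).
2. The α-hydroxy ketone comes from asymmetric epoxidation/Rubottom rearrangement of a Z-silyl enol ether of benzyl-protected propiovanillone. This sets C8.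
3. The tetralin ring and its three stereocentres come from one step: an enantioselective cross radical-cation [4+2] cyclodimerisation of two propenylguaiacol derivatives, giving the all-trans product via endo-aryl approach.
4. Ring order: the carbocycle is formed first, the side chain is attached last, then two deprotections.

## Route

**Step 1**
Reactants: 1 (benzyl isoeugenol), 2 (isoeugenyl acetate, 3–4 equiv)
Product: 3, (1S,2S,3R)-1-[4-(benzyloxy)-3-methoxyphenyl]-6-methoxy-2,3-dimethyl-tetralin-7-yl acetate
Conditions: 3,6-di-tBu-9-mesityl-10-phenylacridinium (2 mol%), chiral IDPi-type imidodiphosphorimidate acid (5 mol%, enantiomer giving 1S,2S,3R), CH2Cl2/PhCF3, blue LEDs, –20 °C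
Reagents that add atoms: none
Why: Ar-propenyl radical-cation cycloaddition to a 1-aryltetralin.
Proposed new method: The excited acridinium oxidises the more electron-rich benzyl ether 1 (Eox ≈ +1.3 V, against ≈ +1.7 V for 2) to 1•+, held as a tight ion pair with the chiral anion. Hole transfer from 2•+ to 1 keeps the radical cation on 1. Neutral 2 attacks the β-carbon of 1•+ (C2–C3 bond), giving a benzylic radical and a benzylic cation. The radical closes onto the ortho carbon of the cation-bearing ring (C1–C8a bond), giving an isotoluene. Reduction by the acridinyl radical and acid-mediated tautomerisation restore the arene. With E,E-alkenes and the aryl group endo, the Ar/Me and Me/Me pairs end up trans–trans; the chiral anion selects the enantiomeric pair. Closest known chemistry: Bauld/Yoon radical-cation Diels–Alder reactions and counteranion-directed photoredox catalysis.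

**Step 2**
Reactants: 3
Product: 4, (1S,2S,3R)-1-(4-hydroxy-3-methoxyphenyl)-6-methoxy-2,3-dimethyl-tetralin-7-yl acetate
Conditions: H2 (1 atm), 10% Pd/C, EtOAc, rt
Reagents that add atoms: none
Why: Hydrogenolysis cleaves only the benzyl aryl ether. The aryl acetate survives, and the C1–aryl bond is a C–C bond, so no stereocentre is touched.

**Step 3**
Reactants: 5 (propiovanillone), 6 (benzyl bromide)
Product: 7, 1-[4-(benzyloxy)-3-methoxyphenyl]propan-1-one
Conditions: BnBr, K2CO3, DMF, 60 °C
Reagents that add atoms: benzyl bromide, BrCc1ccccc1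
Why: Williamson O-benzylation of the phenol, so it cannot interfere with the epoxidation and Mitsunobu steps.

**Step 4**
Reactants: 7, 8 (TBSOTf)
Product: 9, (Z)-tert-butyl{1-[4-(benzyloxy)-3-methoxyphenyl]prop-1-en-1-yloxy}dimethylsilane
Conditions: TBSOTf, Et3N, CH2Cl2, 0 °C
Reagents that add atoms: TBSOTf, C[Si](C)(C(C)(C)C)OS(=O)(=O)C(F)(F)F
Why: Soft enolisation and silylation of an aryl ethyl ketone gives the Z-enol ether, with OSi cis to CH3 and aryl trans to CH3. This is the trans-styrene-like geometry that suits fructose-derived dioxirane epoxidation.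

**Step 5**
Reactants: 9, 10 (Oxone)
Product: 11, (S)-1-[4-(benzyloxy)-3-methoxyphenyl]-2-(TBS-oxy)propan-1-one
Conditions: ent-Shi fructose-derived ketone (20–30 mol%), Oxone, K2CO3, Bu4NHSO4, MeCN/DMM/aq. buffer pH 10.5 with EDTA, 0 °C
Reagents that add atoms: Oxone (KHSO5), [K+].OOS(=O)(=O)[O-]
Why: Shi asymmetric epoxidation of a silyl enol ether, followed by in-situ Rubottom rearrangement (silyl 1,4-shift). The C8–O bond formed in the epoxidation is never broken, so the (S) configuration set there is retained.

**Step 6**
Reactants: 11
Product: 12, (S)-1-[4-(benzyloxy)-3-methoxyphenyl]-2-hydroxypropan-1-one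
Conditions: HF·pyridine, pyridine/THF, 0 °C
Reagents that add atoms: none
Why: Fluoride-mediated removal of the alkyl TBS group under buffered, weakly acidic conditions that do not epimerise the α-centre; the benzyl ether is stable.

**Step 7**
Reactants: 4 (phenol), 12 (acyloin, 1.5 equiv)
Product: 13, (R)-aryloxy ketone (C8 R)
Conditions: PPh3, DIAD, THF, 0 °C to rt
Reagents that add atoms: none
Why: Mitsunobu etherification with a phenol (pKa ≈ 10) inverts the secondary centre, converting (S)-acyloin to the (R)-ether. The C7 aryl acetate is inert.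

**Step 8**
Reactants: 13
Product: 14, (7S,8R) alcohol
Conditions: (S)-Me-CBS oxazaborolidine (10 mol%), BH3·SMe2, THF, –20 °C
Reagents that add atoms: none
Why: CBS reduction is catalyst-controlled, and (S)-CBS delivers the 7S alcohol (aryl as the large group). With C8 = R this gives the erythro (7S,8R) pair. The benzyl ether and acetate survive.

**Step 9**
Reactants: 14
Product: 15, (7S,8R) alcohol with free C7-phenol
Conditions: K2CO3, MeOH, 0 °C to rt
Reagents that add atoms: none
Why: Methanolysis removes the aryl acetate. C7 and C8 are no longer α to a carbonyl, so nothing epimerises.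

**Step 10**
Reactants: 15
Product: 16, target
Conditions: H2 (1 atm), 10% Pd/C, EtOAc/EtOH, rt, 1–2 h
Reagents that add atoms: none
Why: Hydrogenolysis of the last benzyl ether. A short reaction time avoids cleaving the p-hydroxybenzylic C–O bond.

## Compound list
1 | (E)-1-(benzyloxy)-2-methoxy-4-(prop-1-enyl)benzene | COc1cc(/C=C/C)ccc1OCc1ccccc1 | starting material
2 | (E)-isoeugenyl acetate | COc1cc(/C=C/C)ccc1OC(C)=O | starting material
3 | tetralin acetate (Ar-OBn) | COc1cc([C@H]2c3cc(OC(C)=O)c(OC)cc3C[C@@H](C)[C@@H]2C)ccc1OCc1ccccc1 | intermediate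
4 | tetralin phenol acetate | COc1cc([C@H]2c3cc(OC(C)=O)c(OC)cc3C[C@@H](C)[C@@H]2C)ccc1O | intermediate
5 | propiovanillone | CCC(=O)c1ccc(O)c(OC)c1 | starting material
6 | benzyl bromide | BrCc1ccccc1 | starting material (reagent)
7 | 1-[4-(benzyloxy)-3-methoxyphenyl]propan-1-one | CCC(=O)c1ccc(OCc2ccccc2)c(OC)c1 | intermediate
8 | TBSOTf | C[Si](C)(C(C)(C)C)OS(=O)(=O)C(F)(F)F | starting material (reagent)
9 | Z-TBS enol ether | COc1cc(/C(O[Si](C)(C)C(C)(C)C)=C/C)ccc1OCc1ccccc1 | intermediate
10 | Oxone (KHSO5) | [K+].OOS(=O)(=O)[O-] | starting material (reagent)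
11 | (S)-α-TBS-oxy ketone | COc1cc(C(=O)[C@H](C)O[Si](C)(C)C(C)(C)C)ccc1OCc1ccccc1 | intermediate
12 | (S)-α-hydroxy ketone | COc1cc(C(=O)[C@H](C)O)ccc1OCc1ccccc1 | intermediate
13 | (R)-aryloxy ketone | COc1cc(C(=O)[C@@H](C)Oc2ccc([C@H]3c4cc(OC(C)=O)c(OC)cc4C[C@@H](C)[C@@H]3C)cc2OC)ccc1OCc1ccccc1 | intermediate
14 | (7S,8R) alcohol | COc1cc([C@H](O)[C@@H](C)Oc2ccc([C@H]3c4cc(OC(C)=O)c(OC)cc4C[C@@H](C)[C@@H]3C)cc2OC)ccc1OCc1ccccc1 | intermediate
15 | C7-phenol, Ar-OBn | COc1cc([C@H](O)[C@@H](C)Oc2ccc([C@H]3c4cc(O)c(OC)cc4C[C@@H](C)[C@@H]3C)cc2OC)ccc1OCc1ccccc1 | intermediate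
16 | target | COc1cc([C@H](O)[C@@H](C)Oc2ccc([C@H]3c4cc(O)c(OC)cc4C[C@@H](C)[C@@H]3C)cc2OC)ccc1O | target

**Total steps:** 10
**Longest linear sequence:** 8 (benzylation, enol ether, Shi–Rubottom, desilylation, Mitsunobu, CBS reduction, deacetylation, hydrogenolysis)

## Three steps most likely to fail
1. **Step 1 (proposed new method).** Cross-selectivity, [4+2] versus [2+2] cyclobutane formation, and enantioinduction are all uncertain. Benzyl fragmentation from the arene radical cation is also possible.
   Fallback (known chemistry): build the (2S,3R)-2,3-dimethyl-4-arylbutanoyl unit with Evans auxiliary alkylations. Convert it to the Weinreb amide, add the Ar2-Grignard reagent, and reduce to the benzylic alcohol. Close the ring by TFA or BF3 Friedel–Crafts cyclisation to the trans,trans-aryltetralin.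
2. **Step 7 (Mitsunobu on an α-keto carbinol).** Elimination or partial racemisation at C8 is possible.
   Fallback: Williamson coupling of phenol 4 with racemic 2-bromo-1-arylpropan-1-one, then Ru-catalysed asymmetric transfer hydrogenation with dynamic kinetic resolution (HCO2H/Et3N) to set C7 and C8 together.
3. **Step 8 (CBS reduction with a pre-existing C8 centre).** A mismatched pair would lower the diastereomeric ratio.
   Fallback: substrate-controlled chelation reduction with Zn(BH4)2 of the (R)-ketone, which favours the erythro alcohol (Cram-chelate model), with diastereomer separation.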